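No fit to the spring and autumn runs can show what substrate does to the rate, because both were charged with the same amount of it. The five new flasks change exactly that charge.

| flask | substrate | reagent | free catalyst | remark | time |
|---|---|---|---|---|---|
| spring | 4 mM | 6.7 mM | 0.78 mM | run made earlier |  |
| autumn | 4 mM | 5 mM | 0.78 mM | run made earlier |  |
| oak | 4.0 mM | 10.0 mM | 0.78 mM |  | 8.0 h |
| elm | 6.0 mM | 10.0 mM | 0.78 mM |  | 8.0 h |
| birch | 10 mM | 10.0 mM | 0.78 mM |  | 8.0 h |
| cedar | 15 mM | 10.0 mM | 0.78 mM |  | 8.0 h |
| alder | 25 mM | 10.0 mM | 0.78 mM |  | 8.0 h |

| run | time / h | product / % |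
|---|---|---|
| spring | 0.417 | 0 |
| spring | 0.833 | 1.2 |
| spring | 1.33 | 3.8 |
| spring | 1.50 | 4.2 |
| spring | 2.00 | 4.9 |
| spring | 2.50 | 9.2 |
| spring | 3.00 | 10.5 |
| autumn | 0.250 | 0 |
| autumn | 0.333 | 0.6 |
| autumn | 0.500 | 0.3 |
| autumn | 0.833 | 0.9 |
| autumn | 1.33 | 3.2 |
| autumn | 2.00 | 5.6 |
| autumn | 3.00 | 9.1 |

(scatter of a reading: 1 percentage point)

- "hardly changes" means that all values lie within two and a half points (for a concentration: within two and a half percent of the largest)

1. [product] at the end for oak, elm, birch, cedar, alder, in this order
2. how that number moves from the first to the last of them (falls all the way / rises, then falls / rises all the way / falls, then rises / hardly changes)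

At first the two runs seem to disagree: spring holds 1.34 times the reagent of autumn, yet at the last reading its product is 1.15 times autumn's. Reckoned with the fraction of the charge not yet product, that ratio moves only to 1.16. The negative logarithm of this fraction, divided by the reagent charge and the hours, is the clearing constant, and it gives 0.0920 L mol⁻¹ min⁻¹ for spring and 0.106 L mol⁻¹ min⁻¹ for autumn. Autumn's constant predicts 12.0% product in spring, which is 1.5 percentage points from the reading, against a scatter of 1 point. So the scatter of the readings, and not the change to the fraction left, removes the disagreement, and the two runs do not conflict with a rate proportional to reagent.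

The reckoning here carries their mean, the clearing constant 0.0990 L mol⁻¹ min⁻¹. For oak it leaves 62.2% not yet product, which makes 1.51 mM. Carried unchanged, it leaves that same fraction in each flask of the row, and no reading tests this.

The forecast gives 1.1 mM, 1.6 mM, 2.4 mM, 3.2 mM and 4.2 mM, so it rises all the way, and its oak value is lower than this reckoning's. It warns: “Neither run varied substrate, so its order is unknown and this is the weak point.”

The flasks give 1.62 mM, 1.90 mM, 2.15 mM, 2.29 mM and 2.40 mM, so the product rises all the way.

    catalyst intermediate B ⇌ free catalyst + product (K = 0.0430 M, k = 0.0110 min⁻¹)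
    reagent + catalyst intermediate A ⇌ catalyst intermediate B (K = 1300 L mol⁻¹, k = 3.10 L mol⁻¹ min⁻¹)
    substrate + free catalyst ⇌ catalyst intermediate A (K = 240 L mol⁻¹, k = 45.0 L mol⁻¹ min⁻¹)

Reckoned back from the product, the clearing constant is 0.109 L mol⁻¹ min⁻¹ in oak, against 0.0990 L mol⁻¹ min⁻¹ carried, but 0.0211 L mol⁻¹ min⁻¹ in alder, lower than the carried value. In oak, each forward step taken alone, free catalyst has a half-life of 0.13 h at the end and catalyst intermediate A one of 0.37 h as charged, while catalyst intermediate B gives up product with a half-life of 1.05 h, slower than either, and in alder at the end this resting state holds 58.4% of the catalyst, with 7.19% free.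

The readings were generated by integration from invented constants; the scatter is artificial.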